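**Strategy.** The seven-membered ring is cut at C7–C8 and C4–C5 (azulene numbering: C3 carbinol, C4 acyloxy carbon, C8 ketone, C8a quaternary carbon). This leaves an isobutene 1,3-dianion (C5–C6–C7 plus the C6 methyl) and a cyclopentane whose cis carbons C4 and C8 sit at aldehyde and acid level, that is, a cis-fused γ-alkoxy-γ-lactone. The key step exploits this 1,4-dioxygenation (C4–O, C8=O) across the cis ring fusion C3a–C8a: a Lewis-acid [4+3] annulation of the lactone acetal with 2-methylidenepropane-1,3-diylbis(trimethylsilane) closes the seven-membered ring, sets C4 on the convex face and unveils the C4 alcohol and C8 ketone in one operation. The lactone acetal is assembled on a chiral 5-menthyloxybutenolide.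

Key step: step 5

Remark: the target is read as the cis-fused hydroazulene (3a-H, 8a-CH3 and 3-OH on one face; 4-acyloxy and 3-isopropyl on the other; 3R,3aR,4S,8aS), and 1, 2 and 10 are taken as catalogue reagents (1 is otherwise two steps from furfural and (−)-menthol, 10 one step from 3-chloro-2-(chloromethyl)prop-1-ene).

"Menthyloxy" below always means the (1R,2S,5R)-5-methyl-2-(propan-2-yl)cyclohexyloxy group.

Step 1
Reactants: 1 (5R)-5-menthyloxyfuran-2(5H)-one; 2 2-bromo-3-methylbut-1-ene
Product: 5 (3R,4S,5R)-4-(3-methylbut-1-en-2-yl)-5-menthyloxy-3-(prop-2-en-1-yl)oxolan-2-one, via Grignard reagent 3 (not isolated), via magnesium enolate 4 (not isolated)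
Conditions: 2, Mg, THF; then CuBr·SMe2 (10 mol %), 1, THF, −78 °C; then allyl bromide, DMPU, −78 → 0 °C
Reagents that add atoms: 3-bromoprop-1-ene (allyl bromide), C=CCBr
Why: Copper-catalysed conjugate addition of the alkenyl Grignard reagent to the 5-alkoxybutenolide should occur anti to the menthyloxy group (sets C-4), and the magnesium enolate should be allylated anti to the new C-4 substituent (tandem conjugate addition–enolate alkylation), the C-3 centre being only temporary.

Step 2
Reactants: 5 (3R,4S,5R)-4-(3-methylbut-1-en-2-yl)-5-menthyloxy-3-(prop-2-en-1-yl)oxolan-2-one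
Product: 7 (3S,4R,5R)-3-methyl-4-(3-methylbut-1-en-2-yl)-5-menthyloxy-3-(prop-2-en-1-yl)oxolan-2-one, via lithium enolate 6 (not isolated)
Conditions: LDA, THF, −78 °C; then MeI, DMPU, −78 → −20 °C
Reagents that add atoms: iodomethane, CI
Why: Enolate alkylation in which the planar lithium enolate should be methylated on the face anti to the bulky C-4 alkenyl group, which sets the quaternary centre with methyl trans and allyl cis to that group, as the ring closure needs.

Step 3
Reactants: 7 (3S,4R,5R)-3-methyl-4-(3-methylbut-1-en-2-yl)-5-menthyloxy-3-(prop-2-en-1-yl)oxolan-2-one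
Product: 8 (3R,3aR,6aS)-6a-methyl-3-menthyloxy-4-(propan-2-yl)-3,3a,6,6a-tetrahydro-1H-cyclopenta[c]furan-1-one
Conditions: second-generation Grubbs catalyst (5 mol %), toluene, 80 °C
Reagents that add atoms: none
Why: Ring-closing metathesis of the cis-disposed allyl and 1,1-disubstituted alkenyl groups should close the cis-fused cyclopentene (trisubstituted alkene) with loss of ethene and creates no new stereocentre.

Step 4
Reactants: 8 (3R,3aR,6aS)-6a-methyl-3-menthyloxy-4-(propan-2-yl)-3,3a,6,6a-tetrahydro-1H-cyclopenta[c]furan-1-one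
Product: 9 (3R,3aS,4R,6aS)-4-hydroxy-6a-methyl-3-menthyloxy-4-(propan-2-yl)hexahydro-1H-cyclopenta[c]furan-1-one
Conditions: Co(acac)2 (20 mol %), PhSiH3, O2 (1 atm), i-PrOH, rt
Reagents that add atoms: dioxygen, O=O
Why: Mukaiyama hydration, in which hydrogen-atom transfer from the Co–H species formed from Co(acac)2 and PhSiH3 gives the Markovnikov tertiary radical at C-4, which O2 should trap on the convex face of the cis-bicyclo[3.3.0] skeleton (anti to the lactone ring), placing the hydroxyl exo and the isopropyl group endo.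

Step 5
Reactants: 9 (3R,3aS,4R,6aS)-4-hydroxy-6a-methyl-3-menthyloxy-4-(propan-2-yl)hexahydro-1H-cyclopenta[c]furan-1-one; 10 2-methylidenepropane-1,3-diylbis(trimethylsilane)
Product: 14 (3R,3aR,4S,8aS)-3,4-dihydroxy-8a-methyl-6-methylidene-3-(propan-2-yl)-2,3,3a,4,5,6,7,8a-octahydroazulen-8(1H)-one, via silyl ether 11 (not isolated), via allylsilane lactone 12 (not isolated), via bridged silyl ketal 13 (not isolated)
Conditions: 10 (3 equiv), TMSOTf (3 equiv), 2,6-di-tert-butyl-4-methylpyridine, CH2Cl2, −78 → 0 °C; then 1 M HCl, THF, 0 °C; NaHCO3 work-up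
Reagents that add atoms: none
Why: Proposed new method: TMSOTf silylates the tertiary alcohol (11) and ionises the exocyclic menthyl acetal to a bicyclic acyloxocarbenium ion that the electron-rich 2-substituted allylsilane 10 attacks at C-3 (Hosomi–Sakurai) to give 12, after which O-silylation of the lactone carbonyl makes a silyloxy(alkoxy)carbenium ion that the second, now tethered allylsilane attacks to give the bridged silyl ketal 13, and acid hydrolysis opens 13 to hydroxy ketone 14. The closest known reaction types are the Lewis-acid [4+3] annulation of 1,4-dicarbonyl compounds with 1,3-bis-nucleophiles through bicyclic oxocarbenium ions, the Sakurai allylation of γ-alkoxy lactones and the addition of allylsilanes to dialkoxycarbenium ions made from ortho esters; only the use of a silyl-activated lactone carbonyl as the second electrophile is new. The seven-membered carbocycle closes as the three-carbon bridge of an 8-oxabicyclo[3.2.1]octane, by 7-exo-trig attack of the allylsilane terminus on the carbenium carbon (6-exo-trig if counted through the ring oxygen). The one new stereocentre, the former acetal carbon (C-4 of the azulene), is set in the Sakurai event by attack on the convex face of the cis-fused bicycle, anti to the cyclopentane ring, and this places the chain where it can bridge to the lactone carbon with the cyclopentane exo. The step needs the acetal to react before the lactone (secured by the far higher electrophilicity of the acyloxocarbenium ion), 10 to be alkylated only once before it cyclises (excess 10) and no protodesilylation (hindered pyridine base).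

Step 6
Reactants: 14 (3R,3aR,4S,8aS)-3,4-dihydroxy-8a-methyl-6-methylidene-3-(propan-2-yl)-2,3,3a,4,5,6,7,8a-octahydroazulen-8(1H)-one
Product: 15 (3R,3aR,4S,8aS)-3,4-dihydroxy-6,8a-dimethyl-3-(propan-2-yl)-2,3,3a,4,5,8a-hexahydroazulen-8(1H)-one
Conditions: DBU, CH2Cl2, rt
Reagents that add atoms: none
Why: Base-mediated isomerisation of the β,γ-unsaturated ketone through its dienolate should give the thermodynamically favoured conjugated endocyclic enone, and no stereocentre is touched because C-3a and C-8a are not enolisable.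

Step 7
Reactants: 15 (3R,3aR,4S,8aS)-3,4-dihydroxy-6,8a-dimethyl-3-(propan-2-yl)-2,3,3a,4,5,8a-hexahydroazulen-8(1H)-one; 16 4-methoxybenzoyl chloride
Product: 17 (3R,3aR,4S,8aS)-3-hydroxy-6,8a-dimethyl-8-oxo-3-(propan-2-yl)-1,2,3,3a,4,5,8,8a-octahydroazulen-4-yl 4-methoxybenzoate
Conditions: 16, pyridine, DMAP (cat.), CH2Cl2, 0 °C → rt
Reagents that add atoms: none
Why: DMAP-catalysed acylation (nucleophilic catalysis) should esterify the secondary C-4 alcohol selectively, the tertiary C-3 alcohol being too hindered, with retention at C-4 and under conditions mild enough to avoid vinylogous elimination of the new ester.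

**Compound list**

1 | (5R)-5-{[(1R,2S,5R)-5-methyl-2-(propan-2-yl)cyclohexyl]oxy}furan-2(5H)-one | O=C1C=C[C@H](O[C@@H]2C[C@H](C)CC[C@H]2C(C)C)O1 | starting material
2 | 2-bromo-3-methylbut-1-ene | C=C(Br)C(C)C | starting material
3 | (3-methylbut-1-en-2-yl)magnesium bromide | C=C([Mg]Br)C(C)C | intermediate
4 | bromomagnesium (4S,5R)-4-(3-methylbut-1-en-2-yl)-5-menthyloxy-4,5-dihydrofuran-2-olate | Br[Mg]OC1=C[C@@H](C(=C)C(C)C)[C@H](O[C@@H]2C[C@H](C)CC[C@H]2C(C)C)O1 | intermediate
5 | (3R,4S,5R)-4-(3-methylbut-1-en-2-yl)-5-menthyloxy-3-(prop-2-en-1-yl)oxolan-2-one | O=C1[C@H](CC=C)[C@@H](C(=C)C(C)C)[C@H](O[C@@H]2C[C@H](C)CC[C@H]2C(C)C)O1 | intermediate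
6 | lithium (4R,5R)-4-(3-methylbut-1-en-2-yl)-5-menthyloxy-3-(prop-2-en-1-yl)-4,5-dihydrofuran-2-olate | [Li]OC1=C(CC=C)[C@@H](C(=C)C(C)C)[C@H](O[C@@H]2C[C@H](C)CC[C@H]2C(C)C)O1 | intermediate
7 | (3S,4R,5R)-3-methyl-4-(3-methylbut-1-en-2-yl)-5-menthyloxy-3-(prop-2-en-1-yl)oxolan-2-one | O=C1[C@@](C)(CC=C)[C@@H](C(=C)C(C)C)[C@H](O[C@@H]2C[C@H](C)CC[C@H]2C(C)C)O1 | intermediate
8 | (3R,3aR,6aS)-6a-methyl-3-menthyloxy-4-(propan-2-yl)-3,3a,6,6a-tetrahydro-1H-cyclopenta[c]furan-1-one (cis-fused) | O=C1O[C@@H](O[C@@H]3C[C@H](C)CC[C@H]3C(C)C)[C@@H]2C(C(C)C)=CC[C@]12C | intermediate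
9 | (3R,3aS,4R,6aS)-4-hydroxy-6a-methyl-3-menthyloxy-4-(propan-2-yl)hexahydro-1H-cyclopenta[c]furan-1-one | O=C1O[C@@H](O[C@@H]3C[C@H](C)CC[C@H]3C(C)C)[C@@H]2[C@](O)(C(C)C)CC[C@]12C | intermediate
10 | 2-methylidenepropane-1,3-diylbis(trimethylsilane) | C=C(C[Si](C)(C)C)C[Si](C)(C)C | starting material
11 | (3R,3aS,4R,6aS)-6a-methyl-3-menthyloxy-4-(propan-2-yl)-4-[(trimethylsilyl)oxy]hexahydro-1H-cyclopenta[c]furan-1-one | O=C1O[C@@H](O[C@@H]3C[C@H](C)CC[C@H]3C(C)C)[C@@H]2[C@](O[Si](C)(C)C)(C(C)C)CC[C@]12C | intermediate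
12 | (3S,3aR,4R,6aS)-6a-methyl-4-(propan-2-yl)-3-{2-[(trimethylsilyl)methyl]prop-2-en-1-yl}-4-[(trimethylsilyl)oxy]hexahydro-1H-cyclopenta[c]furan-1-one | O=C1O[C@@H](CC(=C)C[Si](C)(C)C)[C@@H]2[C@](O[Si](C)(C)C)(C(C)C)CC[C@]12C | intermediate
13 | (3R,3aR,4S,8S,8aS)-4,8-epoxy-8a-methyl-6-methylidene-3-(propan-2-yl)-3,8-bis[(trimethylsilyl)oxy]decahydroazulene (8-oxabicyclo[3.2.1]octane core, cyclopentane exo) | C[Si](C)(C)O[C@]12CC(=C)C[C@H](O1)[C@@H]1[C@](O[Si](C)(C)C)(C(C)C)CC[C@]21C | intermediate
14 | (3R,3aR,4S,8aS)-3,4-dihydroxy-8a-methyl-6-methylidene-3-(propan-2-yl)-2,3,3a,4,5,6,7,8a-octahydroazulen-8(1H)-one | O[C@H]1CC(=C)CC(=O)[C@@]2(C)CC[C@@](O)(C(C)C)[C@@H]12 | intermediate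
15 | (3R,3aR,4S,8aS)-3,4-dihydroxy-6,8a-dimethyl-3-(propan-2-yl)-2,3,3a,4,5,8a-hexahydroazulen-8(1H)-one | O[C@H]1CC(C)=CC(=O)[C@@]2(C)CC[C@@](O)(C(C)C)[C@@H]12 | intermediate
16 | 4-methoxybenzoyl chloride | COc1ccc(C(=O)Cl)cc1 | starting material
17 | (3R,3aR,4S,8aS)-3-hydroxy-6,8a-dimethyl-8-oxo-3-(propan-2-yl)-1,2,3,3a,4,5,8,8a-octahydroazulen-4-yl 4-methoxybenzoate | COc1ccc(C(=O)O[C@H]2CC(C)=CC(=O)[C@@]3(C)CC[C@@](O)(C(C)C)[C@@H]23)cc1 | target

**Total step count:** 7. **Longest linear sequence:** 7 steps (1 → 17).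

**Steps most likely to fail**

1. Step 5 (Proposed new method). The second ring closure may not take place: the tethered allylsilane of 12 may fail to add to the silyl-activated lactone carbonyl, it may be lost by protodesilylation, or 10 may be alkylated at both ends by two oxocarbenium ions. The fallback uses known chemistry and sets out from 9. Hosomi–Sakurai allylation with [2-(chloromethyl)prop-2-en-1-yl]trimethylsilane (BF3·OEt2, CH2Cl2, −78 °C) should give, by the same convex-face attack, the allylic chloride lactone F1. SmI2 with catalytic NiI2 in THF should then turn the chloride into an allylsamarium species that attacks the lactone carbonyl (intramolecular Barbier-type nucleophilic acyl substitution). Work-up brings the route back at 14.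

2. Step 4. Capture of the tertiary radical by the small O2 molecule may show poor facial selectivity, or the radical may be reduced to the alkane. The fallback sets out from 8. Epoxidation with the bulkier m-CPBA on the convex face should give the epoxide F2. Trans-diaxial opening at the less substituted carbon with PhSeNa [(PhSe)2, NaBH4, EtOH] should give the hydroxy selenide F3. Oxidation with H2O2 and selenoxide syn-elimination away from the carbinol carbon should give the allylic alcohol F4. Hydrogenation (H2, Pd/C) brings the route back at 9.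

3. Step 3. Ring closure may stall at the hindered, α-branched 1,1-disubstituted alkene, so that intermolecular metathesis of the allyl group takes over. The fallback sets out from 7. Ozonolysis of both alkenes (O3, CH2Cl2, −78 °C; then Me2S) should give the keto aldehyde F5. Intramolecular McMurry coupling (TiCl3, Zn–Cu couple, DME, reflux, high dilution) then forms the same ring alkene and brings the route back at 8.

**Further compounds**

F1 | step 5 | (3S,3aR,4R,6aS)-3-[2-(chloromethyl)prop-2-en-1-yl]-4-hydroxy-6a-methyl-4-(propan-2-yl)hexahydro-1H-cyclopenta[c]furan-1-one | O=C1O[C@@H](CC(=C)CCl)[C@@H]2[C@](O)(C(C)C)CC[C@]12C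
F2 | step 4 | 4,5-epoxide of 8 with the epoxide oxygen on the convex face (anti to the lactone ring) | O=C1O[C@@H](O[C@@H]3C[C@H](C)CC[C@H]3C(C)C)[C@@H]2[C@@]4(C(C)C)O[C@H]4C[C@]12C
F3 | step 4 | 5-(phenylselanyl) derivative of 9 with selenium trans to the 4-hydroxyl | O=C1O[C@@H](O[C@@H]3C[C@H](C)CC[C@H]3C(C)C)[C@@H]2[C@](O)(C(C)C)[C@H]([Se]c4ccccc4)C[C@]12C
F4 | step 4 | 5,6-didehydro derivative of 9 (tertiary allylic alcohol) | O=C1O[C@@H](O[C@@H]3C[C@H](C)CC[C@H]3C(C)C)[C@@H]2[C@](O)(C(C)C)C=C[C@]12C
F5 | step 3 | (3S,4R,5R)-3-methyl-4-(2-methylpropanoyl)-5-menthyloxy-3-(2-oxoethyl)oxolan-2-one | O=C1[C@@](C)(CC=O)[C@@H](C(=O)C(C)C)[C@H](O[C@@H]2C[C@H](C)CC[C@H]2C(C)C)O1
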